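**Plan**

- Retrosynthesis: the C5–O and C3–O bonds of the 1,2-dioxolane are cut first, which returns both ring oxygens to O2 and leaves an open-chain (2E)-3,5,7-trimethyl trienoic acid. Then the ethyl ester, the C11–C12 bond (alkylborane plus alkenyl iodide), the C10=C11 and C2=C3 double bonds, the C5–CH3 bond and the C4=C5 bond are cut back to (R)-citronellal; the iodide is cut at C14–C15 into cinnamyl bromide and a silylated propyne.
- Enabling feature: in the dioxolane ring the O–O unit bridges C5 and C3. Without it, C5 is an ordinary tertiary C–H and C3 is the β-carbon of a 3-methylalk-2-enoic acid one CH2 away, the arrangement that hydrogen abstraction, O2 capture and 5-exo peroxyl addition can join.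
- Forward order: the chain is grown linearly from citronellal (Wittig, methyl cuprate, Horner–Wadsworth–Emmons), its isopropylidene end is trimmed to a vinyl group and joined to the dienyl iodide by B-alkyl Suzuki–Miyaura coupling, the ester is hydrolysed, and the only ring is closed last by a non-haem iron, 2-oxoglutarate-dependent dioxygenase with O2.
- Stereochemistry: C7 is taken unchanged from (R)-citronellal. 2E comes from the olefination (minor isomer removed), 12E from syn hydrozirconation/iodination and stereoretentive coupling, 16E from cinnamyl bromide. C3 (S) and C5 (R) are both created in the enzymatic ring closure, so C5 is carried as both epimers until then.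

Key step: step 11

Assumption: a dioxygenase variant that accepts the open-chain acid is taken to be obtainable by screening and directed evolution of known endoperoxide-forming 2-oxoglutarate enzymes; its turnover is balanced as acid + 2 O2 + 2-oxoglutaric acid + L-ascorbic acid → target + succinic acid + CO2 + H2O + dehydroascorbic acid; C5 is written 5RS and left open in the SMILES of all open-chain compounds.

**Step 1**
Reactants: 1 (R)-citronellal; 2 1-(triphenylphosphoranylidene)propan-2-one
Product: 3 (3E,6R)-6,10-dimethylundeca-3,9-dien-2-one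
Conditions: toluene, 90 °C
Reagents that add atoms: none
Why: Wittig olefination of an unhindered aldehyde with a ketone-stabilised ylide should be reliably (E)-selective, and the stereocentre, β to the aldehyde, is not at risk.

**Step 2**
Reactants: 3 (3E,6R)-6,10-dimethylundeca-3,9-dien-2-one
Product: 4 (4RS,6R)-4,6,10-trimethylundec-9-en-2-one
Conditions: Me2CuLi (from MeLi and CuI), Et2O, −78 → −20 °C; aq. NH4Cl
Reagents that add atoms: methyllithium, [Li]C
Why: Conjugate addition of Me2CuLi to a β-monosubstituted acyclic enone is standard; the new methyl-bearing centre (the later C5) forms without control, which is intended because it is flattened in the key step.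

**Step 3**
Reactants: 4 (4RS,6R)-4,6,10-trimethylundec-9-en-2-one; 5 triethyl phosphonoacetate
Product: 7 ethyl (2E,5RS,7R)-3,5,7,11-tetramethyldodeca-2,10-dienoate, via sodium triethyl phosphonoacetate 6 (not isolated)
Conditions: NaH, THF, 0 °C; then 4, 65 °C; dilute HCl work-up; chromatography
Reagents that add atoms: none
Why: Horner–Wadsworth–Emmons olefination of a methyl ketone, in which the larger CH2R group and the ester prefer to end up trans, so the (2E) ester should predominate and the minor (2Z) isomer is removed by chromatography at this stage.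

**Step 4**
Reactants: 7 ethyl (2E,5RS,7R)-3,5,7,11-tetramethyldodeca-2,10-dienoate
Product: 9 ethyl (2E,5RS,7R)-3,5,7-trimethyl-10-oxodec-2-enoate, via ozonide 8 (not isolated)
Conditions: O3, CH2Cl2, −78 °C, Sudan Red 7B indicator; then PPh3, −78 °C → rt
Reagents that add atoms: ozone, [O-][O+]=O
Why: Ozonolysis is much faster at the electron-rich trisubstituted alkene than at the conjugated ester alkene, so titration to the indicator end point and reductive work-up should cleave only the isopropylidene unit.

**Step 5**
Reactants: 9 ethyl (2E,5RS,7R)-3,5,7-trimethyl-10-oxodec-2-enoate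
Product: 10 ethyl (2E,5RS,7R)-3,5,7-trimethylundeca-2,10-dienoate
Conditions: Ph3PCH3Br, KOtBu, THF, 0 °C; then 9, −78 → 0 °C
Reagents that add atoms: methyltriphenylphosphonium bromide, C[P+](c1ccccc1)(c1ccccc1)c1ccccc1.[Br-]
Why: Wittig methylenation of an aldehyde with the preformed non-stabilised ylide is fast at low temperature and should leave the enoate ester untouched.

**Step 6**
Reactants: 11 (E)-cinnamyl bromide; 12 1-(trimethylsilyl)propyne
Product: 14 trimethyl[(5E)-6-phenylhex-5-en-1-yn-1-yl]silane, via lithiated 1-(trimethylsilyl)propyne 13 (not isolated)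
Conditions: 12, n-BuLi, THF, −78 °C; then 11, −78 °C → rt
Reagents that add atoms: none
Why: SN2 alkylation of the propargylic lithium reagent by a primary allylic bromide, in which the silyl group disfavours allene formation and the styrene geometry is not touched.

**Step 7**
Reactants: 14 trimethyl[(5E)-6-phenylhex-5-en-1-yn-1-yl]silane
Product: 15 [(1E)-hex-1-en-5-yn-1-yl]benzene
Conditions: K2CO3, MeOH, rt
Reagents that add atoms: none
Why: Base-catalysed methanolysis of an alkynyl C–Si bond (protodesilylation) is mild and specific for this bond.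

**Step 8**
Reactants: 15 [(1E)-hex-1-en-5-yn-1-yl]benzene
Product: 17 [(1E,5E)-6-iodohexa-1,5-dien-1-yl]benzene, via alkenylzirconocene chloride 16 (not isolated)
Conditions: Cp2Zr(H)Cl, THF, rt, dark; then I2, 0 °C
Reagents that add atoms: iodine, [I][I]
Why: Hydrozirconation of a terminal alkyne is syn, puts zirconium on the terminal carbon and is much faster than reaction at the 1,2-disubstituted styrene alkene, and iodinolysis of the C–Zr bond proceeds with retention, which fixes the geometry of the later C12=C13 bond as E.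

**Step 9**
Reactants: 10 ethyl (2E,5RS,7R)-3,5,7-trimethylundeca-2,10-dienoate; 17 [(1E,5E)-6-iodohexa-1,5-dien-1-yl]benzene
Product: 19 ethyl (2E,5RS,7R,12E,16E)-3,5,7-trimethyl-17-phenylheptadeca-2,12,16-trienoate, via B-alkyl-9-BBN adduct 18 (not isolated)
Conditions: 9-BBN, THF, 0 °C → rt; then 17, PdCl2(dppf) (cat.), AsPh3, Cs2CO3, DMF/H2O, rt
Reagents that add atoms: none
Why: 9-BBN should add to the terminal carbon of the monosubstituted alkene only (the trisubstituted enoate is inert), and the B-alkyl Suzuki–Miyaura coupling with an alkenyl iodide forms the sp3–sp2 bond C11–C12 with retention of the (E) geometry.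

**Step 10**
Reactants: 19 ethyl (2E,5RS,7R,12E,16E)-3,5,7-trimethyl-17-phenylheptadeca-2,12,16-trienoate
Product: 20 (2E,5RS,7R,12E,16E)-3,5,7-trimethyl-17-phenylheptadeca-2,12,16-trienoic acid
Conditions: LiOH, THF/MeOH/H2O, 40 °C; then 1 M HCl to pH 3
Reagents that add atoms: lithium hydroxide, [Li+].[OH-]
Why: Saponification of an ethyl ester; the β,β-disubstituted enoate hydrolyses slowly but is not prone to conjugate addition, and mild warming should suffice without moving the double bond.

**Step 11**
Reactants: 20 (2E,5RS,7R,12E,16E)-3,5,7-trimethyl-17-phenylheptadeca-2,12,16-trienoic acid; 21 dioxygen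
Product: 22 2-{(3S,5R)-3,5-dimethyl-5-[(2R,7E,11E)-2-methyl-12-phenyldodeca-7,11-dien-1-yl]-1,2-dioxolan-3-yl}acetic acid
Conditions: endoperoxide-forming non-haem iron 2-oxoglutarate-dependent dioxygenase variant (cell-free extract), FeSO4 (cat.), 2-oxoglutarate, sodium L-ascorbate, air, HEPES buffer pH 7.5, 5% DMSO, 25 °C
Reagents that add atoms: none
Why: Proposed new method: the divalent iron centre should activate a first O2 with 2-oxoglutarate to a tetravalent iron oxo species that, directly or through an active-site tyrosyl radical, removes the tertiary C5 hydrogen; the planar C5 radical traps a second O2, the peroxyl radical adds to C3 of the enoate, and ascorbate (or the tyrosine O–H) hands a hydrogen atom to the resulting C2 radical and returns iron to the divalent state. The closest known reaction types are the endoperoxide formation of verruculogen synthase, an enzyme of this family, the peroxyl radical cyclisation by which cyclooxygenase builds the dioxolane ring of prostaglandin endoperoxides from a fatty acid, and 5-exo peroxyl radical cyclisations of unsaturated hydroperoxides; no enzyme is known to do this on a branched enoic acid, so a variant has to be found by screening homologues and improved by directed evolution. The one ring closes 5-exo-trig: the outer oxygen of the C5 peroxyl radical attacks C3 and the radical is left outside the ring on C2. Both new stereocentres are set by the protein and not by the substrate, the side of the flat C5 radical left open to O2 giving 5R and the face of the (2E)-enoate held towards the peroxyl radical giving 3S, which places the two ring methyl groups trans. The step needs site selectivity for C5–H over the allylic C4 hydrogens, the tertiary C7 hydrogen and the allylic hydrogens at C11, C14 and C15, and what the substrate offers for this is its free carboxylate as a binding anchor four bonds from C5, the rigid enoate next to it and a long lipophilic tail that can be held away from iron; regioselectivity of ring closure is inherent, since C3 is the only alkene carbon within reach of a five-membered transition state. Because C5 is planar in the radical, either C5 epimer of 20 should lead to 22 provided it is bound.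

**Compound list**

1 | (R)-citronellal, (3R)-3,7-dimethyloct-6-enal | C[C@H](CCC=C(C)C)CC=O | starting material
2 | 1-(triphenylphosphoranylidene)propan-2-one | CC(=O)C=P(c1ccccc1)(c1ccccc1)c1ccccc1 | starting material
3 | (3E,6R)-6,10-dimethylundeca-3,9-dien-2-one | C[C@H](CCC=C(C)C)C/C=C/C(C)=O | intermediate
4 | (4RS,6R)-4,6,10-trimethylundec-9-en-2-one | C[C@H](CCC=C(C)C)CC(C)CC(C)=O | intermediate
5 | triethyl phosphonoacetate | CCOC(=O)CP(=O)(OCC)OCC | starting material
6 | sodium triethyl phosphonoacetate (sodium salt of 5, not isolated) | CCOC(=O)[CH-]P(=O)(OCC)OCC.[Na+] | intermediate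
7 | ethyl (2E,5RS,7R)-3,5,7,11-tetramethyldodeca-2,10-dienoate | C[C@H](CCC=C(C)C)CC(C)C/C(C)=C/C(=O)OCC | intermediate
8 | ethyl (2E,5RS,7R)-9-(5,5-dimethyl-1,2,4-trioxolan-3-yl)-3,5,7-trimethylnon-2-enoate (ozonide of 7, not isolated) | C[C@H](CCC1OOC(C)(C)O1)CC(C)C/C(C)=C/C(=O)OCC | intermediate
9 | ethyl (2E,5RS,7R)-3,5,7-trimethyl-10-oxodec-2-enoate | C[C@H](CCC=O)CC(C)C/C(C)=C/C(=O)OCC | intermediate
10 | ethyl (2E,5RS,7R)-3,5,7-trimethylundeca-2,10-dienoate | C[C@H](CCC=C)CC(C)C/C(C)=C/C(=O)OCC | intermediate
11 | (E)-cinnamyl bromide, [(1E)-3-bromoprop-1-en-1-yl]benzene | BrC/C=C/c1ccccc1 | starting material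
12 | 1-(trimethylsilyl)propyne, trimethyl(prop-1-yn-1-yl)silane | CC#C[Si](C)(C)C | starting material
13 | [3-(trimethylsilyl)prop-2-yn-1-yl]lithium (lithiated 12, not isolated) | [Li]CC#C[Si](C)(C)C | intermediate
14 | trimethyl[(5E)-6-phenylhex-5-en-1-yn-1-yl]silane | C[Si](C)(C)C#CCC/C=C/c1ccccc1 | intermediate
15 | [(1E)-hex-1-en-5-yn-1-yl]benzene | C#CCC/C=C/c1ccccc1 | intermediate
16 | Cp2Zr(Cl)[(1E,5E)-6-phenylhexa-1,5-dien-1-yl], alkenylzirconocene chloride (not isolated; cyclopentadienyl rings written as anions) | Cl[Zr+2]/C=C/CC/C=C/c1ccccc1.c1cc[cH-]c1.c1cc[cH-]c1 | intermediate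
17 | [(1E,5E)-6-iodohexa-1,5-dien-1-yl]benzene | I/C=C/CC/C=C/c1ccccc1 | intermediate
18 | ethyl (2E,5RS,7R)-11-(9-borabicyclo[3.3.1]nonan-9-yl)-3,5,7-trimethylundec-2-enoate (not isolated) | C[C@H](CCCCB1C2CCCC1CCC2)CC(C)C/C(C)=C/C(=O)OCC | intermediate
19 | ethyl (2E,5RS,7R,12E,16E)-3,5,7-trimethyl-17-phenylheptadeca-2,12,16-trienoate | C[C@H](CCCC/C=C/CC/C=C/c1ccccc1)CC(C)C/C(C)=C/C(=O)OCC | intermediate
20 | (2E,5RS,7R,12E,16E)-3,5,7-trimethyl-17-phenylheptadeca-2,12,16-trienoic acid | C[C@H](CCCC/C=C/CC/C=C/c1ccccc1)CC(C)C/C(C)=C/C(=O)O | intermediate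
21 | dioxygen | O=O | starting material
22 | 2-{(3S,5R)-3,5-dimethyl-5-[(2R,7E,11E)-2-methyl-12-phenyldodeca-7,11-dien-1-yl]-1,2-dioxolan-3-yl}acetic acid | C[C@H](CCCC/C=C/CC/C=C/c1ccccc1)C[C@]1(C)C[C@@](C)(CC(=O)O)OO1 | target

**Step count and risks**

Total step count: 11. Longest linear sequence: 8 steps from (R)-citronellal (steps 1–5, 9, 10, 11); the iodide 17 takes 3 steps (6–8).

Steps most likely to fail:

1. Step 11 (the step labelled as a proposed new method). What may go wrong: no variant may accept the acid at a useful rate; hydrogen abstraction may occur at C4 or in the unsaturated tail instead of at C5; O2 capture and ring closure may proceed without facial control; or the C2 radical may be oxygenated instead of reduced. The fallback uses known chemistry, builds the peroxide ring chemically before the tail is attached, sets out from 3 and returns at 22.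
   - Conjugate addition of Me2CuLi to 3 with TMSCl trapping should give the silyl enol ether trimethyl{[(6R)-4,6,10-trimethylundeca-2,9-dien-2-yl]oxy}silane F1.
   - Saegusa–Ito oxidation (Pd(OAc)2, MeCN) should give the β,β-disubstituted enone (6R)-4,6,10-trimethylundeca-3,9-dien-2-one F2.
   - Acid-catalysed conjugate addition of aqueous H2O2 should close the cyclic peroxyhemiketal 5-[(2R)-2,6-dimethylhept-5-en-1-yl]-3,5-dimethyl-1,2-dioxolan-3-ol F3, which MeOH/TsOH should convert into the peroxyketal 5-[(2R)-2,6-dimethylhept-5-en-1-yl]-3-methoxy-3,5-dimethyl-1,2-dioxolane F4.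
   - TiCl4-mediated substitution through the peroxycarbenium ion with the trimethylsilyl ketene acetal of ethyl acetate should give ethyl 2-{(3S,5R)-5-[(2R)-2,6-dimethylhept-5-en-1-yl]-3,5-dimethyl-1,2-dioxolan-3-yl}acetate F5. No control of C3 and C5 is expected, so F5 would be separated from its ring diastereomers by chromatography.
   - The tail is then attached as in steps 4, 5 and 9, which the hindered dialkyl peroxide is expected to survive: ozonolysis through the ozonide ethyl 2-{(3S,5R)-5-[(2R)-4-(5,5-dimethyl-1,2,4-trioxolan-3-yl)-2-methylbutyl]-3,5-dimethyl-1,2-dioxolan-3-yl}acetate F6 to the aldehyde ethyl 2-{(3S,5R)-3,5-dimethyl-5-[(2R)-2-methyl-5-oxopentyl]-1,2-dioxolan-3-yl}acetate F7; methylenation to ethyl 2-{(3S,5R)-3,5-dimethyl-5-[(2R)-2-methylhex-5-en-1-yl]-1,2-dioxolan-3-yl}acetate F8; hydroboration to the borane ethyl 2-{(3S,5R)-5-[(2R)-6-(9-borabicyclo[3.3.1]nonan-9-yl)-2-methylhexyl]-3,5-dimethyl-1,2-dioxolan-3-yl}acetate F9; coupling with 17 to ethyl 2-{(3S,5R)-3,5-dimethyl-5-[(2R,7E,11E)-2-methyl-12-phenyldodeca-7,11-dien-1-yl]-1,2-dioxolan-3-yl}acetate F10.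
   - Hydrolysis of F10 with LiOH/H2O2 at 0 °C gives 22.

2. Step 3. What may go wrong: the olefination of the methyl ketone may show too little preference for the 2E geometry, and the geometric isomers (each a pair of C5 epimers) may not separate cleanly. The fallback sets out from 4 and returns at 7, fixing the geometry by syn carbometalation. Kinetic deprotonation of 4 at the methyl group (LDA, −78 °C), phosphorylation with ClP(O)(OEt)2 to the enol phosphate diethyl (6R)-4,6,10-trimethylundeca-1,9-dien-2-yl phosphate F11 and elimination with more LDA should give the terminal alkyne (6R)-4,6,10-trimethylundec-9-en-1-yne F12. Zirconium-catalysed methylalumination (Me3Al, Cp2ZrCl2 cat., CH2Cl2) adds methyl and aluminium syn to give the alkenylalane dimethyl[(1E,6R)-2,4,6,10-tetramethylundeca-1,9-dien-1-yl]alumane F13, and acylation with ethyl chloroformate with retention gives 7 as the 2E isomer only.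

3. Step 4. What may go wrong: over-oxidation, with ozone also cleaving the conjugated C2=C3 bond once the isopropylidene group is consumed. The fallback sets out from 7 and returns at 9, replacing ozone by a two-stage cleavage. mCPBA (CH2Cl2, NaHCO3, 0 °C) should epoxidise only the electron-rich trisubstituted alkene to ethyl (2E,5RS,7R)-9-(3,3-dimethyloxiran-2-yl)-3,5,7-trimethylnon-2-enoate F14, and H5IO6 (THF/H2O) cleaves the epoxide to 9 and acetone.

**Further compounds**

F1 | step 11 | trimethyl{[(6R)-4,6,10-trimethylundeca-2,9-dien-2-yl]oxy}silane | C[C@H](CCC=C(C)C)CC(C)C=C(C)O[Si](C)(C)C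
F2 | step 11 | (6R)-4,6,10-trimethylundeca-3,9-dien-2-one | C[C@H](CCC=C(C)C)CC(C)=CC(C)=O
F3 | step 11 | 5-[(2R)-2,6-dimethylhept-5-en-1-yl]-3,5-dimethyl-1,2-dioxolan-3-ol | C[C@H](CCC=C(C)C)CC1(C)CC(C)(O)OO1
F4 | step 11 | 5-[(2R)-2,6-dimethylhept-5-en-1-yl]-3-methoxy-3,5-dimethyl-1,2-dioxolane | C[C@H](CCC=C(C)C)CC1(C)CC(C)(OC)OO1
F5 | step 11 | ethyl 2-{(3S,5R)-5-[(2R)-2,6-dimethylhept-5-en-1-yl]-3,5-dimethyl-1,2-dioxolan-3-yl}acetate | C[C@H](CCC=C(C)C)C[C@]1(C)C[C@@](C)(CC(=O)OCC)OO1
F6 | step 11 | ethyl 2-{(3S,5R)-5-[(2R)-4-(5,5-dimethyl-1,2,4-trioxolan-3-yl)-2-methylbutyl]-3,5-dimethyl-1,2-dioxolan-3-yl}acetate | C[C@H](CCC1OOC(C)(C)O1)C[C@]1(C)C[C@@](C)(CC(=O)OCC)OO1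
F7 | step 11 | ethyl 2-{(3S,5R)-3,5-dimethyl-5-[(2R)-2-methyl-5-oxopentyl]-1,2-dioxolan-3-yl}acetate | C[C@H](CCC=O)C[C@]1(C)C[C@@](C)(CC(=O)OCC)OO1
F8 | step 11 | ethyl 2-{(3S,5R)-3,5-dimethyl-5-[(2R)-2-methylhex-5-en-1-yl]-1,2-dioxolan-3-yl}acetate | C[C@H](CCC=C)C[C@]1(C)C[C@@](C)(CC(=O)OCC)OO1
F9 | step 11 | ethyl 2-{(3S,5R)-5-[(2R)-6-(9-borabicyclo[3.3.1]nonan-9-yl)-2-methylhexyl]-3,5-dimethyl-1,2-dioxolan-3-yl}acetate | C[C@H](CCCCB1C2CCCC1CCC2)C[C@]1(C)C[C@@](C)(CC(=O)OCC)OO1
F10 | step 11 | ethyl 2-{(3S,5R)-3,5-dimethyl-5-[(2R,7E,11E)-2-methyl-12-phenyldodeca-7,11-dien-1-yl]-1,2-dioxolan-3-yl}acetate | C[C@H](CCCC/C=C/CC/C=C/c1ccccc1)C[C@]1(C)C[C@@](C)(CC(=O)OCC)OO1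
F11 | step 3 | diethyl (6R)-4,6,10-trimethylundeca-1,9-dien-2-yl phosphate | C[C@H](CCC=C(C)C)CC(C)CC(=C)OP(=O)(OCC)OCC
F12 | step 3 | (6R)-4,6,10-trimethylundec-9-en-1-yne | C[C@H](CCC=C(C)C)CC(C)CC#C
F13 | step 3 | dimethyl[(1E,6R)-2,4,6,10-tetramethylundeca-1,9-dien-1-yl]alumane | C[C@H](CCC=C(C)C)CC(C)C/C(C)=C/[Al](C)C
F14 | step 4 | ethyl (2E,5RS,7R)-9-(3,3-dimethyloxiran-2-yl)-3,5,7-trimethylnon-2-enoate | C[C@H](CCC1OC1(C)C)CC(C)C/C(C)=C/C(=O)OCC
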